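The acyl chain is cut out of a ring. Carboxyl carbon C1, methylenes C2–C4 and alkyne carbons C5 and C6 are the six carbons of a cyclohexanone (C5 the ketone carbon, C6 its α-carbon, C1 the β-carbon), and C7≡C8 sits on C6 as an alkynyl group. Eschenmoser–Tanabe fragmentation of the matching α,β-epoxy ketone, a 1-alkynyl-7-oxabicyclo[4.1.0]heptan-2-one carrying the furyl-terminated chain, cuts the bond between the two epoxide carbons and in one operation delivers the C1 aldehyde and the C5≡C6 alkyne, already conjugated to C7≡C8. Oxidation and esterification with a furyl diynol made by Cadiot–Chodkiewicz coupling finish the target; both furan rings are spectators.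

Key step: step 7

Remark: the target has no stereocentre; the stereocentres of 9, 11 and 12 are racemic and vanish in step 7, and their SMILES show one enantiomer of the racemate.

Remark: both halves begin with the same 2-lithiofuran, so it is made once as a titrated THF solution (step 1) and divided between steps 2 and 9.

Step 1
Reactants: 1 furan
Product: 2 2-lithiofuran (furan-2-yllithium), held as a THF solution at 0 °C under argon
Conditions: n-BuLi (1.0 equiv), THF, −20 °C → 0 °C; solution titrated and divided in two portions
Reagents that add atoms: n-butyllithium, [Li]CCCC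
Why: Deprotonative α-lithiation of furan next to the ring oxygen is clean with n-BuLi in THF, and the resulting solution is stable for hours at 0 °C, so one batch can serve both alkylations.

Step 2
Reactants: 2 2-lithiofuran; 3 1,11-dibromoundecane
Product: 4 2-(11-bromoundecyl)furan
Conditions: solution of 2 added by cannula to 3 (3 equiv), THF, −78 °C → rt
Reagents that add atoms: none
Why: The furyllithium displaces one bromide in an SN2 alkylation, with inverse addition to an excess of the (recoverable) dibromide keeping double alkylation low.

Step 3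
Reactants: 4 2-(11-bromoundecyl)furan
Product: 5 2-(tridec-12-yn-1-yl)furan
Conditions: LiC≡CH·H2NCH2CH2NH2, DMSO, 10 °C → rt
Reagents that add atoms: lithium acetylide–ethylenediamine complex, [Li+].[C-]#C.NCCN
Why: SN2 alkylation of lithium acetylide on an unhindered primary bromide in DMSO should install the terminal alkyne without affecting the furan.

Step 4
Reactants: 6 cyclohex-2-en-1-one
Product: 7 2-iodocyclohex-2-en-1-one
Conditions: I2, K2CO3, DMAP (cat.), THF/H2O, rt
Reagents that add atoms: iodine, II
Why: Nucleophile-catalysed α-iodination of a cyclic enone (conjugate addition of DMAP, iodination, elimination) is the standard route to 2-iodocycloalkenones.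

Step 5
Reactants: 5 2-(tridec-12-yn-1-yl)furan; 7 2-iodocyclohex-2-en-1-one
Product: 8 2-[13-(furan-2-yl)tridec-1-yn-1-yl]cyclohex-2-en-1-one
Conditions: PdCl2(PPh3)2 (cat.), CuI (cat.), i-Pr2NH, THF, 0 °C → rt
Reagents that add atoms: none
Why: Sonogashira coupling should proceed at or below room temperature because α-iodoenones undergo oxidative addition readily, and the furan and enone are inert to these conditions.

Step 6
Reactants: 8 2-[13-(furan-2-yl)tridec-1-yn-1-yl]cyclohex-2-en-1-one
Product: 9 racemic 1-[13-(furan-2-yl)tridec-1-yn-1-yl]-7-oxabicyclo[4.1.0]heptan-2-one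
Conditions: 30% aq H2O2, NaOH (cat.), MeOH/THF, 0 °C
Reagents that add atoms: hydrogen peroxide, OO
Why: Weitz–Scheffer nucleophilic epoxidation (hydroperoxide adds to the enone β-carbon, then closure on oxygen) should give the necessarily cis-fused epoxide as a racemate whose two stereocentres are erased in step 7, while furan and alkyne are inert to alkaline peroxide.

Step 7
Reactants: 9 racemic 1-[13-(furan-2-yl)tridec-1-yn-1-yl]-7-oxabicyclo[4.1.0]heptan-2-one; 10 p-toluenesulfonylhydrazide
Product: 13 19-(furan-2-yl)nonadeca-5,7-diynal, via tosylhydrazone 11 (not isolated), via hydroxy azoalkene 12 (not isolated)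
Conditions: TsNHNH2 (1.0 equiv), AcOH/CH2Cl2, −20 °C, then → rt
Reagents that add atoms: none
Why: Eschenmoser–Tanabe fragmentation (locants of 9): 10 condenses with the C2 ketone to give tosylhydrazone 11, which opens the C1–O bond of the epoxide to azoalkene 12 with the oxygen left on C6, and a Grob-type fragmentation of 12 then forms the C6 aldehyde, breaks the C1–C6 ring bond between the former epoxide carbons, turns C2–C1 into a triple bond (C5≡C6 of 13, conjugated to C7≡C8) and releases N2 and p-toluenesulfinic acid. The closest known reaction type is the fragmentation of 2-substituted 2,3-epoxycyclohexanone sulfonylhydrazones to alk-5-ynals. No ring is closed and no stereocentre is created; both stereocentres of 9 are destroyed, so the racemate serves. The selectivity needed is C–C cleavage ahead of capture of the new aldehyde by hydrazide or cyclisation of 12 to a pyrazole-type by-product; the six-membered ring holds the C1–C6 bond anti-periplanar to the departing C2–N bond across the azoalkene double bond, and forming 11 at −20 °C with exactly one equivalent of 10 leaves no free hydrazide when 13 appears. Acetic acid in dichloromethane at or below room temperature should be tolerated by the 2-alkylfuran and the diyne.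

Step 8
Reactants: 13 19-(furan-2-yl)nonadeca-5,7-diynal
Product: 15 19-(furan-2-yl)nonadeca-5,7-diynoic acid, via sodium carboxylate 14 (not isolated)
Conditions: Ag2O, aq NaOH, THF/EtOH, 0 °C → rt; then cold dilute HCl to pH 3
Reagents that add atoms: sodium hydroxide (aqueous; its hydroxide supplies the second carboxyl oxygen), [Na+].[OH-]
Why: Ag2O oxidation of the aldehyde hydrate (Tollens-type) should give the carboxylate under mild alkaline conditions that spare the furan and the internal diyne, which is why chlorite, an oxidant of 2-alkylfurans, is avoided.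

Step 9
Reactants: 2 2-lithiofuran; 16 1-bromo-4-chlorobutane
Product: 17 2-(4-chlorobutyl)furan
Conditions: second portion of the solution of 2, then 16 (1.1 equiv), THF, −78 °C → rt
Reagents that add atoms: none
Why: 2-Furyllithium displaces bromide much faster than chloride (SN2), so the bromochloroalkane should give the monoalkylated chloride without a large excess of electrophile.

Step 10
Reactants: 17 2-(4-chlorobutyl)furan
Product: 18 2-(hex-5-yn-1-yl)furan
Conditions: LiC≡CH·H2NCH2CH2NH2, DMSO, rt → 40 °C
Reagents that add atoms: lithium acetylide–ethylenediamine complex, [Li+].[C-]#C.NCCN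
Why: SN2 alkylation of lithium acetylide in DMSO is effective for primary chlorides on gentle warming.

Step 11
Reactants: 19 pent-4-yn-1-ol
Product: 20 5-bromopent-4-yn-1-ol
Conditions: NBS, AgNO3 (cat.), acetone, rt
Reagents that add atoms: N-bromosuccinimide, O=C1CCC(=O)N1Br
Why: Silver-catalysed electrophilic bromination of the terminal alkyne C–H gives the 1-bromoalkyne, and it is placed on the furan-free partner because NBS would attack a furan.

Step 12
Reactants: 18 2-(hex-5-yn-1-yl)furan; 20 5-bromopent-4-yn-1-ol
Product: 21 11-(furan-2-yl)undeca-4,6-diyn-1-ol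
Conditions: CuCl (cat.), NH2OH·HCl, 30% aq n-BuNH2, MeOH, 0 °C, slow addition of 20
Reagents that add atoms: none
Why: Cadiot–Chodkiewicz coupling of a terminal alkyne with a 1-bromoalkyne should give the unsymmetrical 1,3-diyne, with hydroxylamine keeping the copper monovalent to suppress oxidative homocoupling and the free alcohol tolerated.

Step 13
Reactants: 15 19-(furan-2-yl)nonadeca-5,7-diynoic acid; 21 11-(furan-2-yl)undeca-4,6-diyn-1-ol
Product: 22 11-(furan-2-yl)undeca-4,6-diyn-1-yl 19-(furan-2-yl)nonadeca-5,7-diynoate
Conditions: DCC, DMAP (cat.), CH2Cl2, 0 °C → rt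
Reagents that add atoms: none
Why: Steglich esterification (carbodiimide activation with DMAP acyl transfer) should join the acid to the primary alcohol under neutral conditions compatible with both furans and both diynes.

Compound list
1 | furan | c1ccoc1 | starting material
2 | 2-lithiofuran (furan-2-yllithium), held as a titrated THF solution | [Li]c1ccco1 | intermediate
3 | 1,11-dibromoundecane | BrCCCCCCCCCCCBr | starting material
4 | 2-(11-bromoundecyl)furan | BrCCCCCCCCCCCc1ccco1 | intermediate
5 | 2-(tridec-12-yn-1-yl)furan, i.e. 13-(furan-2-yl)tridec-1-yne | C#CCCCCCCCCCCCc1ccco1 | intermediate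
6 | cyclohex-2-en-1-one | O=C1C=CCCC1 | starting material
7 | 2-iodocyclohex-2-en-1-one | O=C1C(I)=CCCC1 | intermediate
8 | 2-[13-(furan-2-yl)tridec-1-yn-1-yl]cyclohex-2-en-1-one | O=C1CCCC=C1C#CCCCCCCCCCCCc1ccco1 | intermediate
9 | racemic cis-fused 1-[13-(furan-2-yl)tridec-1-yn-1-yl]-7-oxabicyclo[4.1.0]heptan-2-one | O=C1CCC[C@@H]2O[C@]12C#CCCCCCCCCCCCc1ccco1 | intermediate
10 | p-toluenesulfonylhydrazide | Cc1ccc(cc1)S(=O)(=O)NN | starting material
11 | p-toluenesulfonylhydrazone of 9 at C2 (racemic, epoxide intact, C=N geometry not defined) | Cc1ccc(cc1)S(=O)(=O)NN=C1CCC[C@@H]2O[C@]12C#CCCCCCCCCCCCc1ccco1 | intermediate (not isolated)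
12 | racemic 2-[13-(furan-2-yl)tridec-1-yn-1-yl]-3-[(E)-(4-methylphenyl)sulfonyldiazenyl]cyclohex-2-en-1-ol | Cc1ccc(cc1)S(=O)(=O)/N=N/C1=C(C#CCCCCCCCCCCCc2ccco2)[C@@H](O)CCC1 | intermediate (not isolated)
13 | 19-(furan-2-yl)nonadeca-5,7-diynal | O=CCCCC#CC#CCCCCCCCCCCCc1ccco1 | intermediate
14 | sodium 19-(furan-2-yl)nonadeca-5,7-diynoate | [Na+].[O-]C(=O)CCCC#CC#CCCCCCCCCCCCc1ccco1 | intermediate (not isolated)
15 | 19-(furan-2-yl)nonadeca-5,7-diynoic acid | OC(=O)CCCC#CC#CCCCCCCCCCCCc1ccco1 | intermediate
16 | 1-bromo-4-chlorobutane | ClCCCCBr | starting material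
17 | 2-(4-chlorobutyl)furan | ClCCCCc1ccco1 | intermediate
18 | 2-(hex-5-yn-1-yl)furan | C#CCCCCc1ccco1 | intermediate
19 | pent-4-yn-1-ol | OCCCC#C | starting material
20 | 5-bromopent-4-yn-1-ol | OCCCC#CBr | intermediate
21 | 11-(furan-2-yl)undeca-4,6-diyn-1-ol | OCCCC#CC#CCCCCc1ccco1 | intermediate
22 | 11-(furan-2-yl)undeca-4,6-diyn-1-yl 19-(furan-2-yl)nonadeca-5,7-diynoate | O=C(CCCC#CC#CCCCCCCCCCCCc1ccco1)OCCCC#CC#CCCCCc1ccco1 | target

Total step count: 13. Longest linear sequence: 8 steps (1, 2, 3, 5, 6, 7, 8, 13).

Steps most likely to fail

Step 7. The hydrazone may fragment incompletely, the freed aldehyde may condense with hydrazide, or the azoalkene may cyclise or tautomerise instead of undergoing C–C cleavage. The fallback builds the diyne by C–C coupling instead of ring cleavage. Hex-5-ynoic acid would be brominated at the alkyne terminus (NBS, cat. AgNO3, acetone) to 6-bromohex-5-ynoic acid F1. F1 would then be coupled with alkyne 5 under Cadiot–Chodkiewicz conditions (CuCl, NH2OH·HCl, aq n-BuNH2, MeOH, 0 °C), giving acid 15 after acidification. This fallback sets out from 5 and rejoins the route at 15, bypassing steps 4 to 8.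

Step 6. Hydroperoxide or hydroxide may attack the carbonyl or open the strained product, or conjugate addition to the hindered cross-conjugated enynone may be sluggish. The fallback replaces nucleophilic epoxidation by a hydroxyl-directed one. Enynone 8 would be reduced under Luche conditions (NaBH4, CeCl3·7H2O, MeOH, 0 °C) to racemic 2-[13-(furan-2-yl)tridec-1-yn-1-yl]cyclohex-2-en-1-ol F2. Directed epoxidation (VO(acac)2 cat., t-BuOOH 1.1 equiv, CH2Cl2, 0 °C) should be faster than oxidation of the remote furan and would give racemic syn-1-[13-(furan-2-yl)tridec-1-yn-1-yl]-7-oxabicyclo[4.1.0]heptan-2-ol F3. Dess–Martin periodinane with NaHCO3 in CH2Cl2 would then oxidise F3 to 9. This fallback sets out from 8 and rejoins at 9.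

Step 12. Homocoupling of the bromoalkyne or of the terminal alkyne (halogen–copper exchange, adventitious oxidation) may erode the cross-coupling. The fallback is an oxidative Hay heterocoupling under statistical control, with no haloalkyne. Alkyne 18 and a fivefold excess of pent-4-yn-1-ol 19 (CuCl, TMEDA, air, acetone, rt) would give 21 directly. The symmetrical by-products deca-4,6-diyne-1,10-diol F4 and 1,12-di(furan-2-yl)dodeca-5,7-diyne F5 differ widely in polarity from 21 and would be removed by chromatography. This fallback sets out from 18 (with 19), rejoins at 21 and omits step 11.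

Further compounds
F1 | step 7 | 6-bromohex-5-ynoic acid | OC(=O)CCCC#CBr
F2 | step 6 | racemic 2-[13-(furan-2-yl)tridec-1-yn-1-yl]cyclohex-2-en-1-ol | O[C@@H]1CCCC=C1C#CCCCCCCCCCCCc1ccco1
F3 | step 6 | racemic syn-1-[13-(furan-2-yl)tridec-1-yn-1-yl]-7-oxabicyclo[4.1.0]heptan-2-ol | O[C@@H]1CCC[C@@H]2O[C@]12C#CCCCCCCCCCCCc1ccco1
F4 | step 12 | deca-4,6-diyne-1,10-diol | OCCCC#CC#CCCCO
F5 | step 12 | 1,12-di(furan-2-yl)dodeca-5,7-diyne | c1coc(CCCCC#CC#CCCCCc2ccco2)c1
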